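**Retrosynthetic overview**
- Target ⇐ tert-butyl ester ⇐ sp3–sp3 bond between C4 and C5 of the nonenoic acid chain: a chiral γ-bromo ester plus a geminal bis(acetoxymethyl) alkene. Replacing only the acetate trans to the furylethyl chain sets the Z-alkene and leaves the target's own acetate in place.
- Bis(acetoxymethyl) alkene ⇐ cross-metathesis of 3-(but-3-enyl)furan (3-bromofuran + butenyl Grignard) with the symmetric 2-methylidenepropane-1,3-diyl diacetate, so no E/Z question arises at that stage.
- Bromo ester ⇐ hydroxy ester ⇐ seven-membered lactone by reduction to the lactol and isopropylidene Wittig reaction.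
- Key step: lactone ⇐ achiral tert-butyl 4-oxocyclohexane-1-carboxylate by enantiotopic-group-selective Baeyer–Villiger oxidation. It sets the only stereocentre, and the two ring arms become the homoprenyl chain and the C3–C4 tether.
- Rings: the furan is bought; the only ring made is the oxepanone (six-to-seven ring expansion), opened again one step later.

Assumption: all numbered starting materials are purchased, and the monooxygenase variant that gives the (S)-lactone in step 3 is picked from an enzyme panel (cyclohexanone- and cyclopentanone-monooxygenase types often give opposite enantiomers on 4-substituted cyclohexanones).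

**Step 1**
Reactants: 1 3-bromofuran; 2 but-3-en-1-ylmagnesium bromide
Product: 3 3-(but-3-en-1-yl)furan
Conditions: NiCl2(dppp) (2 mol%), 2 (1.3 equiv., THF), Et2O, 0 °C to reflux
Reagents that add atoms: none
Why: Kumada–Corriu coupling, in which the nickel–diphosphine catalyst joins the furan C–Br bond to the primary alkyl Grignard faster than β-hydride elimination and the remote terminal alkene is inert.

**Step 2**
Reactants: 3 3-(but-3-en-1-yl)furan; 4 2-methylidenepropane-1,3-diyl diacetate
Product: 5 2-[3-(furan-3-yl)propylidene]propane-1,3-diyl diacetate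
Conditions: second-generation Hoveyda–Grubbs catalyst [RuCl2(H2IMes)(=CH-C6H4-2-OiPr)] (5 mol%), 4 (4 equiv.), CH2Cl2, 40 °C, argon sweep
Reagents that add atoms: none
Why: olefin cross-metathesis of a terminal olefin with an excess of a symmetric 1,1-disubstituted olefin, driven by loss of ethene; because the two acetoxymethyl arms are identical the trisubstituted alkene forms as one compound.

**Step 3**
Reactants: 6 tert-butyl 4-oxocyclohexane-1-carboxylate
Product: 7 tert-butyl (4S)-7-oxooxepane-4-carboxylate
Conditions: cyclohexanone monooxygenase ((S)-selective variant), NADPH (cat.), glucose dehydrogenase, D-glucose, air, phosphate buffer pH 8/5% MeOH, 25 °C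
Reagents that add atoms: dioxygen, O=O
Why: enzymatic Baeyer–Villiger oxidation with enantiotopic-group selection, in which the flavin peroxide in the chiral active site lets only one of the two equivalent C(O)–CH2 bonds migrate, so the achiral ketone becomes the (4S)-lactone; this carbon is C2 of the target, where the same spatial arrangement is named R because the ranking of the two arms changes.

**Step 4**
Reactants: 7 tert-butyl (4S)-7-oxooxepane-4-carboxylate; 8 isopropyltriphenylphosphonium iodide
Product: 11 tert-butyl (2S)-2-(2-hydroxyethyl)-6-methylhept-5-enoate, via phosphorus ylide 9 (not isolated), via lactol 10 (not isolated)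
Conditions: i-Bu2AlH (1.05 equiv.), toluene, −78 °C, 1 h; then 9 [from 8 (2.5 equiv.), n-BuLi (2.4 equiv.), THF, 0 °C] added at −78 °C, warm to 20 °C; aq. potassium sodium tartrate
Reagents that add atoms: none
Why: one-pot lactone half-reduction and Wittig olefination, in which the lactone is reduced to the aluminium lactolate much faster than the tert-butyl ester and its latent aldehyde reacts with the unstabilised ylide (two methyl groups, so no E/Z issue), while the stereocentre α to the hindered ester is not enolised.

**Step 5**
Reactants: 11 tert-butyl (2S)-2-(2-hydroxyethyl)-6-methylhept-5-enoate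
Product: 12 tert-butyl (2S)-2-(2-bromoethyl)-6-methylhept-5-enoate
Conditions: CBr4 (1.3 equiv.), PPh3 (1.4 equiv.), 2,6-lutidine (0.5 equiv.), CH2Cl2, 0 °C
Reagents that add atoms: carbon tetrabromide, BrC(Br)(Br)Br
Why: Appel reaction, an SN2 displacement of the primary alkoxyphosphonium by bromide under buffered conditions that leaves the trisubstituted alkene, the tert-butyl ester and the stereocentre untouched.

**Step 6**
Reactants: 12 tert-butyl (2S)-2-(2-bromoethyl)-6-methylhept-5-enoate; 5 2-[3-(furan-3-yl)propylidene]propane-1,3-diyl diacetate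
Product: 13 tert-butyl (2R,6Z)-6-(acetoxymethyl)-9-(furan-3-yl)-2-(4-methylpent-3-en-1-yl)non-6-enoate
Conditions: NiCl2(dme) (10 mol%), 4,4′,4″-tri-tert-butyl-2,2′:6′,2″-terpyridine (10 mol%), Zn dust (2 equiv.), 5 (2 equiv., excess recovered), DMA/THF, 40 °C
Reagents that add atoms: none
Why: nickel-catalysed reductive cross-electrophile coupling of an alkyl bromide with an allylic acetate, in which zerovalent nickel ionises the less hindered acetoxymethyl group (trans to the furylethyl chain) to the syn η3-allyl complex and the alkyl group is delivered to its CH2 terminus, so the remaining acetate ends up cis to the chain (6Z); the stereocentre is remote from the radical site and keeps its configuration.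

**Step 7**
Reactants: 13 tert-butyl (2R,6Z)-6-(acetoxymethyl)-9-(furan-3-yl)-2-(4-methylpent-3-en-1-yl)non-6-enoate
Product: 15 (2R,6Z)-6-(acetoxymethyl)-9-(furan-3-yl)-2-(4-methylpent-3-en-1-yl)non-6-enoic acid, via trimethylsilyl ester 14 (not isolated)
Conditions: Me3SiOSO2CF3 (3 equiv.), 2,6-lutidine (4 equiv.), CH2Cl2, 0 °C; then pH 5 aqueous buffer
Reagents that add atoms: none
Why: silyl triflate-mediated tert-butyl ester cleavage, in which O-silylation releases 2-methylpropene under non-protic buffered conditions and the silyl ester hydrolyses on work-up, sparing the primary acetate that aqueous base would remove.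

**Compound list**
1 | 3-bromofuran | Brc1ccoc1 | starting material
2 | but-3-en-1-ylmagnesium bromide | C=CCC[Mg]Br | starting material
3 | 3-(but-3-en-1-yl)furan | C=CCCc1ccoc1 | intermediate
4 | 2-methylidenepropane-1,3-diyl diacetate | CC(=O)OCC(=C)COC(C)=O | starting material
5 | 2-[3-(furan-3-yl)propylidene]propane-1,3-diyl diacetate | CC(=O)OCC(COC(C)=O)=CCCc1ccoc1 | intermediate
6 | tert-butyl 4-oxocyclohexane-1-carboxylate | CC(C)(C)OC(=O)C1CCC(=O)CC1 | starting material
7 | tert-butyl (4S)-7-oxooxepane-4-carboxylate | O=C1CC[C@@H](CCO1)C(=O)OC(C)(C)C | intermediate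
8 | isopropyltriphenylphosphonium iodide | CC(C)[P+](c1ccccc1)(c1ccccc1)c1ccccc1.[I-] | starting material
9 | (propan-2-ylidene)triphenylphosphorane | CC(C)=P(c1ccccc1)(c1ccccc1)c1ccccc1 | intermediate
10 | tert-butyl (4S)-7-hydroxyoxepane-4-carboxylate (lactol, present as its diisobutylaluminium alkoxide) | OC1CC[C@@H](CCO1)C(=O)OC(C)(C)C | intermediate
11 | tert-butyl (2S)-2-(2-hydroxyethyl)-6-methylhept-5-enoate | CC(C)=CCC[C@@H](CCO)C(=O)OC(C)(C)C | intermediate
12 | tert-butyl (2S)-2-(2-bromoethyl)-6-methylhept-5-enoate | CC(C)=CCC[C@@H](CCBr)C(=O)OC(C)(C)C | intermediate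
13 | tert-butyl (2R,6Z)-6-(acetoxymethyl)-9-(furan-3-yl)-2-(4-methylpent-3-en-1-yl)non-6-enoate | CC(=O)OC/C(=C\CCc1ccoc1)CCC[C@H](CCC=C(C)C)C(=O)OC(C)(C)C | intermediate
14 | trimethylsilyl (2R,6Z)-6-(acetoxymethyl)-9-(furan-3-yl)-2-(4-methylpent-3-en-1-yl)non-6-enoate | CC(=O)OC/C(=C\CCc1ccoc1)CCC[C@H](CCC=C(C)C)C(=O)O[Si](C)(C)C | intermediate
15 | (2R,6Z)-6-(acetoxymethyl)-9-(furan-3-yl)-2-(4-methylpent-3-en-1-yl)non-6-enoic acid | CC(=O)OC/C(=C\CCc1ccoc1)CCC[C@H](CCC=C(C)C)C(=O)O | target

**Step count**
Total: 7 steps. Longest linear sequence: 5 steps (6 → 7 → 11 → 12 → 13 → 15).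

**Steps most likely to fail, with fallbacks**

Step 3 (enzymatic desymmetrisation). The bulky, polar tert-butyl ester may be a poor monooxygenase substrate or give low ee. The fallback sets out from ketone 6 and desymmetrises it with a chiral base instead. Lithium bis(1-phenylethyl)amide (enantiomer chosen for the S product) with in situ Me3SiCl in THF at −78 °C gives the silyl enol ether tert-butyl (1S)-4-[(trimethylsilyl)oxy]cyclohex-3-ene-1-carboxylate F1. Ozonolysis (O3, CH2Cl2/MeOH, −78 °C) with NaBH4 work-up cleaves the enol double bond to the hydroxy acid (4S)-4-(tert-butoxycarbonyl)-6-hydroxyhexanoic acid F2. Yamaguchi lactonisation (2,4,6-trichlorobenzoyl chloride, Et3N, then DMAP, toluene, high dilution) closes the seven-membered ring and comes back to the route at lactone 7.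

Step 6 (reductive coupling). Three things can go wrong:
- the free primary radical may cyclise 6-exo onto the homoprenyl alkene;
- the product, still an allylic acetate, may couple a second time;
- the η3-allyl intermediate may leak to the E-isomer.

The fallback sets out from 5 and 12, fixes the geometry before the coupling and avoids a free radical. Lipase PS (phosphate buffer/acetone) hydrolyses the less hindered acetate of 5, the one trans to the chain, to [(2Z)-5-(furan-3-yl)-2-(hydroxymethyl)pent-2-en-1-yl] acetate F3. PPh3 and N-chlorosuccinimide in CH2Cl2 at 0 °C give the allylic chloride [(2E)-2-(chloromethyl)-5-(furan-3-yl)pent-2-en-1-yl] acetate F4 with the double bond unchanged. Bromide 12 is inserted by Zn dust/LiCl in THF at 50 °C to give [(3S)-3-(tert-butoxycarbonyl)-7-methyloct-6-en-1-yl]zinc bromide F5. F5 is coupled with F4 under CoBr2 catalysis (THF/NMP, −10 °C), an SN2-type allylation that retains alkene geometry, and comes back at 13.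

Step 7 (ester cleavage). The silyl triflate may ionise the allylic acetate or let the cation attack the furan. The fallback sets out from 13 and removes the acetate before the acid step. K2CO3 in MeOH at 0 °C gives the allylic alcohol tert-butyl (2R,6Z)-9-(furan-3-yl)-6-(hydroxymethyl)-2-(4-methylpent-3-en-1-yl)non-6-enoate F6. Its tert-butyl ester is cleaved on silica gel in refluxing toluene (or with 85% aqueous H3PO4 in toluene) to the hydroxy acid (2R,6Z)-9-(furan-3-yl)-6-(hydroxymethyl)-2-(4-methylpent-3-en-1-yl)non-6-enoic acid F7. Ac2O/pyridine, followed by aqueous hydrolysis of the mixed anhydride, acetylates the primary alcohol and comes back at target 15.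

**Further compounds**
F1 | step 3 | tert-butyl (1S)-4-[(trimethylsilyl)oxy]cyclohex-3-ene-1-carboxylate | C[Si](C)(C)OC1=CC[C@H](CC1)C(=O)OC(C)(C)C
F2 | step 3 | (4S)-4-(tert-butoxycarbonyl)-6-hydroxyhexanoic acid | OCC[C@H](CCC(=O)O)C(=O)OC(C)(C)C
F3 | step 6 | [(2Z)-5-(furan-3-yl)-2-(hydroxymethyl)pent-2-en-1-yl] acetate | CC(=O)OC/C(=C\CCc1ccoc1)CO
F4 | step 6 | [(2E)-2-(chloromethyl)-5-(furan-3-yl)pent-2-en-1-yl] acetate | CC(=O)OC/C(=C\CCc1ccoc1)CCl
F5 | step 6 | [(3S)-3-(tert-butoxycarbonyl)-7-methyloct-6-en-1-yl]zinc bromide | Br[Zn]CC[C@H](CCC=C(C)C)C(=O)OC(C)(C)C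
F6 | step 7 | tert-butyl (2R,6Z)-9-(furan-3-yl)-6-(hydroxymethyl)-2-(4-methylpent-3-en-1-yl)non-6-enoate | OC/C(=C\CCc1ccoc1)CCC[C@H](CCC=C(C)C)C(=O)OC(C)(C)C
F7 | step 7 | (2R,6Z)-9-(furan-3-yl)-6-(hydroxymethyl)-2-(4-methylpent-3-en-1-yl)non-6-enoic acid | OC/C(=C\CCc1ccoc1)CCC[C@H](CCC=C(C)C)C(=O)O
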